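**Plan**
Retrosynthesis, in order of cutting: the benzyl ether on the ring B phenol; O1–C2 of ring C (back to a 2'-hydroxy-α-methoxychalcone); C4a–C8a and C5–C6 of ring A; C4–C4a; C2=C3.
Enabling feature: ring A (C4a, C5, C6, C7, C8, C8a) carries oxygen on the three adjacent carbons C7, C8 and C8a beside the acyl-bearing C4a; C3, C2 and C1 of a squarate-derived 2,3-dimethoxycyclobutenone hand over exactly this pattern.
Forward: ring B is bought as isovanillin; C2=C3 comes from an aldol condensation and C4–C4a from acylation of a stannylvinyllithium; ring A is built by Stille coupling (C5–C6) and 4π opening/6π closure (C4a–C8a); ring C closes last (O1–C2), before debenzylation.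
Stereochemistry: the target has no stereocentre; the E vinylstannane derives from the E bis-stannane with retention, the Z enol ether is the thermodynamic condensation product, and every transient sp3 centre is racemic and is erased.

Key step: step 7

Assumption: the 4-chlorocyclobutenone is taken to survive brief handling at or below room temperature but not storage, so it is made and coupled on the same day.

**Step 1**
Reactants: 1 dimethyl squarate (3,4-dimethoxycyclobut-3-ene-1,2-dione)
Product: 2 4-hydroxy-2,3-dimethoxycyclobut-2-en-1-one (racemic)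
Conditions: LiAlH(OtBu)3 (1.05 equiv), THF, −78 → −20 °C; then H2O, 0 °C
Reagents that add atoms: none
Why: Chemoselective 1,2-reduction of one of the two equivalent vinylogous-ester carbonyls by a bulky hydride, the aluminium alkoxide formed being too electron-rich for a second hydride transfer at low temperature; the new centre is racemic and disappears in step 7.

**Step 2**
Reactants: 2 4-hydroxy-2,3-dimethoxycyclobut-2-en-1-one
Product: 3 4-chloro-2,3-dimethoxycyclobut-2-en-1-one (racemic)
Conditions: PPh3, CCl4, CH2Cl2, 0 °C → rt; pentane trituration, short silica plug, used at once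
Reagents that add atoms: carbon tetrachloride, ClC(Cl)(Cl)Cl
Why: Appel reaction, in which chloride displaces the alkoxyphosphonium group of the allylic, α-keto alcohol under neutral conditions, so the acid-triggered loss of methanol from 2 is avoided and the conjugated vinylogous ester is retained.

**Step 3**
Reactants: 4 isovanillin (3-hydroxy-4-methoxybenzaldehyde)
Product: 5 3-benzyloxy-4-methoxybenzaldehyde
Conditions: BnBr, K2CO3, DMF, rt
Reagents that add atoms: benzyl bromide, BrCc1ccccc1
Why: Williamson ether synthesis on the only phenol, which masks it against the alkoxide, Grignard and organolithium reagents of steps 4 to 6 and can be removed at the end by hydrogenolysis.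

**Step 4**
Reactants: 5 3-benzyloxy-4-methoxybenzaldehyde; 6 methyl methoxyacetate
Product: 7 methyl (Z)-3-(3-benzyloxy-4-methoxyphenyl)-2-methoxyprop-2-enoate
Conditions: NaOMe, MeOH, reflux (excess 6)
Reagents that add atoms: none
Why: Aldol condensation of the ester enolate with a non-enolisable aromatic aldehyde (Claisen–Schmidt type) followed by E1cB loss of water; the reversible sequence should settle on the Z enol ether, in which the aryl group is trans to the ester.

**Step 5**
Reactants: 7 methyl (Z)-3-(3-benzyloxy-4-methoxyphenyl)-2-methoxyprop-2-enoate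
Product: 8 (Z)-3-(3-benzyloxy-4-methoxyphenyl)-N,2-dimethoxy-N-methylprop-2-enamide
Conditions: MeNHOMe·HCl, iPrMgCl, THF, −20 → 0 °C
Reagents that add atoms: N,O-dimethylhydroxylamine hydrochloride, CNOC.Cl
Why: Direct aminolysis of the ester by the chloromagnesium amide of N,O-dimethylhydroxylamine (Weinreb amide formation), which should leave the donor-substituted alkene and both ethers untouched.

**Step 6**
Reactants: 8 (Z)-3-(3-benzyloxy-4-methoxyphenyl)-N,2-dimethoxy-N-methylprop-2-enamide; 9 (E)-1,2-bis(tributylstannyl)ethene
Product: 11 (1E,4Z)-5-(3-benzyloxy-4-methoxyphenyl)-4-methoxy-1-(tributylstannyl)penta-1,4-dien-3-one, via (E)-2-(tributylstannyl)vinyllithium 10 (not isolated)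
Conditions: 9, n-BuLi (1.0 equiv), THF, −78 °C; then 8, −78 → −40 °C; then H2O
Reagents that add atoms: none
Why: Tin–lithium exchange gives the E vinyllithium with retention, and its addition to the Weinreb amide stops at the chelated tetrahedral adduct (Weinreb ketone synthesis), so the β-stannyl dienone is released only on work-up and is not attacked a second time.

**Step 7**
Reactants: 3 4-chloro-2,3-dimethoxycyclobut-2-en-1-one; 11 (1E,4Z)-5-(3-benzyloxy-4-methoxyphenyl)-4-methoxy-1-(tributylstannyl)penta-1,4-dien-3-one
Product: 15 (Z)-3-(3-benzyloxy-4-methoxyphenyl)-1-(2-hydroxy-3,4-dimethoxyphenyl)-2-methoxyprop-2-en-1-one, via 4-alkenylcyclobutenone 12 (not isolated), via dienylketene 13 (not isolated), via cyclohexa-2,4-dienone tautomer 14 (not isolated)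
Conditions: PdCl2(PhCN)2 (5 mol %), tri(2-furyl)phosphine (10 mol %), 1,4-dioxane, 50 °C; then 100 °C
Reagents that add atoms: none
Why: Zerovalent palladium, formed in the flask from divalent PdCl2(PhCN)2, inserts into the allylic, α-keto C–Cl bond of 3 to give an oxocyclobutenyl palladium chloride, which accepts the alkenyl group from tin with retention of the E geometry and reductively eliminates at the hydrogen-bearing carbon to form the C5–C6 bond of 12 (Stille coupling). At 100 °C 12 opens by a thermal conrotatory 4π electrocyclic reaction to dienylketene 13, whose ketene carbon closes onto the acyl-bearing alkene carbon in a thermal disrotatory 6π electrocyclisation that forms the C4a–C8a bond and ring A, and enolisation of 14 to the hydrogen-bonded 2-acylphenol makes the sequence irreversible. The closest known reaction type is the palladium-catalysed coupling of 4-chlorocyclobutenones with alkenylstannanes followed by thermal benzannulation of the 4-alkenylcyclobutenones to phenols. No stereocentre remains in 15, the sp3 centres of 12 and 14 being transient and racemic, while the Z enol ether and the benzyl ether are spectators. Two selectivities are needed: bond formation at C4 and not at C2 of the oxocyclobutenyl unit, secured by the lower substitution at C4 and by the vinylogous-ester conjugation kept in 12, and inward rotation of the alkenyl group on ring opening, secured because the outward-rotated ketene recloses reversibly and only the inward rotamer is drained by the 6π closure. The substitution of ring A then follows from connectivity alone, since C1, C2 and C3 of the cyclobutenone become C8a, C8 and C7 with their three oxygens and C4 becomes C6.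

**Step 8**
Reactants: 15 (Z)-3-(3-benzyloxy-4-methoxyphenyl)-1-(2-hydroxy-3,4-dimethoxyphenyl)-2-methoxyprop-2-en-1-one
Product: 17 2-(3-benzyloxy-4-methoxyphenyl)-3,7,8-trimethoxy-4H-chromen-4-one, via 3-methoxyflavanone 16 (not isolated)
Conditions: I2 (10 mol %), DMSO, 120 °C
Reagents that add atoms: none
Why: Iodine/DMSO oxidative cyclisation of a 2'-hydroxychalcone, in which 6-endo oxa-Michael addition of the phenol gives flavanone 16, iodination at C3 and loss of HI aromatise the pyranone, and DMSO reoxidises HI to iodine; aryl methyl and benzyl ethers normally tolerate these conditions.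

**Step 9**
Reactants: 17 2-(3-benzyloxy-4-methoxyphenyl)-3,7,8-trimethoxy-4H-chromen-4-one
Product: 18 diplotrin B, 2-(3-hydroxy-4-methoxyphenyl)-3,7,8-trimethoxy-4H-chromen-4-one
Conditions: H2 (1 atm), palladium on carbon (Pd/C, 10 wt % Pd), EtOAc/MeOH, rt
Reagents that add atoms: none
Why: Catalytic hydrogenolysis of the benzyl aryl ether, under which the tetrasubstituted C2=C3 bond of the flavone, the ketone and the methyl ethers should remain unchanged.

**Compound list**
1 | dimethyl squarate (3,4-dimethoxycyclobut-3-ene-1,2-dione) | COC1=C(OC)C(=O)C1=O | starting material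
2 | 4-hydroxy-2,3-dimethoxycyclobut-2-en-1-one (racemic) | COC1=C(OC)C(=O)C1O | intermediate
3 | 4-chloro-2,3-dimethoxycyclobut-2-en-1-one (racemic) | COC1=C(OC)C(=O)C1Cl | intermediate
4 | isovanillin (3-hydroxy-4-methoxybenzaldehyde) | COc1ccc(C=O)cc1O | starting material
5 | 3-benzyloxy-4-methoxybenzaldehyde | COc1ccc(C=O)cc1OCc1ccccc1 | intermediate
6 | methyl methoxyacetate | COCC(=O)OC | starting material
7 | methyl (Z)-3-(3-benzyloxy-4-methoxyphenyl)-2-methoxyprop-2-enoate | COC(=O)/C(OC)=C/c1ccc(OC)c(OCc2ccccc2)c1 | intermediate
8 | (Z)-3-(3-benzyloxy-4-methoxyphenyl)-N,2-dimethoxy-N-methylprop-2-enamide | CON(C)C(=O)/C(OC)=C/c1ccc(OC)c(OCc2ccccc2)c1 | intermediate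
9 | (E)-1,2-bis(tributylstannyl)ethene | CCCC[Sn](CCCC)(CCCC)/C=C/[Sn](CCCC)(CCCC)CCCC | starting material
10 | (E)-2-(tributylstannyl)vinyllithium (not isolated) | CCCC[Sn](CCCC)(CCCC)/C=C/[Li] | intermediate
11 | (1E,4Z)-5-(3-benzyloxy-4-methoxyphenyl)-4-methoxy-1-(tributylstannyl)penta-1,4-dien-3-one | CCCC[Sn](CCCC)(CCCC)/C=C/C(=O)/C(OC)=C/c1ccc(OC)c(OCc2ccccc2)c1 | intermediate
12 | 4-[(1E,4Z)-5-(3-benzyloxy-4-methoxyphenyl)-4-methoxy-3-oxopenta-1,4-dien-1-yl]-2,3-dimethoxycyclobut-2-en-1-one (racemic, not isolated) | COC1=C(OC)C(=O)C1/C=C/C(=O)/C(OC)=C/c1ccc(OC)c(OCc2ccccc2)c1 | intermediate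
13 | (3E,5E,8Z)-9-(3-benzyloxy-4-methoxyphenyl)-2,3,8-trimethoxynona-1,3,5,8-tetraene-1,7-dione (dienylketene, C2 and C5 cis across C3=C4, not isolated) | O=C=C(OC)/C(OC)=C\C=C\C(=O)/C(OC)=C/c1ccc(OC)c(OCc2ccccc2)c1 | intermediate
14 | 6-[(Z)-3-(3-benzyloxy-4-methoxyphenyl)-2-methoxyprop-2-enoyl]-2,3-dimethoxycyclohexa-2,4-dien-1-one (racemic, not isolated) | COC1=C(OC)C(=O)C(C=C1)C(=O)/C(OC)=C/c1ccc(OC)c(OCc2ccccc2)c1 | intermediate
15 | (Z)-3-(3-benzyloxy-4-methoxyphenyl)-1-(2-hydroxy-3,4-dimethoxyphenyl)-2-methoxyprop-2-en-1-one | COc1ccc(C(=O)/C(OC)=C/c2ccc(OC)c(OCc3ccccc3)c2)c(O)c1OC | intermediate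
16 | 2-(3-benzyloxy-4-methoxyphenyl)-3,7,8-trimethoxychroman-4-one (racemic, cis/trans mixture, not isolated) | COc1ccc(C2Oc3c(OC)c(OC)ccc3C(=O)C2OC)cc1OCc1ccccc1 | intermediate
17 | 2-(3-benzyloxy-4-methoxyphenyl)-3,7,8-trimethoxy-4H-chromen-4-one | COc1ccc(-c2oc3c(OC)c(OC)ccc3c(=O)c2OC)cc1OCc1ccccc1 | intermediate
18 | diplotrin B, 2-(3-hydroxy-4-methoxyphenyl)-3,7,8-trimethoxy-4H-chromen-4-one | COc1ccc(-c2oc3c(OC)c(OC)ccc3c(=O)c2OC)cc1O | target

**Totals**
Total step count: 9.
Longest linear sequence: 7 steps (steps 3, 4, 5, 6, 7, 8 and 9, from isovanillin); the cyclobutenone branch (steps 1 and 2) joins at step 7.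

**Steps most likely to fail**

Step 2. The activated C4 substituent may ionise during chlorination or isolation, with loss of methanol to the semisquarate or hydrolysis back to the alcohol, so that little chloride reaches the coupling. The fallback sets out from 2 and replaces the chloride by an allylic ester. Acetylation (Ac2O, pyridine, catalytic DMAP, CH2Cl2, 0 °C) should give the storable 4-acetoxy-2,3-dimethoxycyclobut-2-en-1-one F1. F1 and stannane 11 are then joined under allylic-acetate Stille conditions (Pd2(dba)3, tri(2-furyl)phosphine, LiCl, DMF, 50 °C), where zerovalent palladium ionises the acetate to the same oxocyclobutenyl palladium species. Heating to 100 °C should carry the coupled cyclobutenone 12 through 13 and 14. The fallback comes back to the route at 15.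

Step 7. Tin-to-palladium transfer from the electron-poor β-stannyl enone may be slow enough for the oxocyclobutenyl palladium intermediate to decompose or for the stannane to be protonated off. Carbon–carbon bond formation at the methoxy-bearing allyl terminus would also divert material to the regioisomeric phenol. The fallback sets out from 5 and builds ring C on a purchased ring A. Claisen–Schmidt condensation of 5 with commercial 1-(2-hydroxy-3,4-dimethoxyphenyl)ethanone (KOH, EtOH, rt) should give (E)-3-(3-benzyloxy-4-methoxyphenyl)-1-(2-hydroxy-3,4-dimethoxyphenyl)prop-2-en-1-one F2. Algar–Flynn–Oyamada oxidation (H2O2, NaOH, MeOH, 0 °C → rt) should convert it into 2-(3-benzyloxy-4-methoxyphenyl)-3-hydroxy-7,8-dimethoxy-4H-chromen-4-one F3. O-Methylation of the only free hydroxyl (MeI, K2CO3, acetone, reflux) then gives the protected flavone. The fallback comes back to the route at 17 and passes by steps 7 and 8.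

Step 8. Electrophilic iodine may attack the electron-rich enol ether carbon and trigger 5-exo closure to benzofuranone products, or iodide may remove the C3 methyl group from the iodinated intermediate. The fallback sets out from 15 and separates ring closure from dehydrogenation without any halogen. Base-mediated oxa-Michael cyclisation (NaOAc, EtOH, reflux) should give flavanone 16, which is isolated this time. Dehydrogenation with DDQ (1,4-dioxane, reflux) then leads back to the route at 17. This fallback makes no compound outside the compound list (F0).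

**Further compounds**
F1 | step 2 | 4-acetoxy-2,3-dimethoxycyclobut-2-en-1-one (racemic) | COC1=C(OC)C(=O)C1OC(C)=O
F2 | step 7 | (E)-3-(3-benzyloxy-4-methoxyphenyl)-1-(2-hydroxy-3,4-dimethoxyphenyl)prop-2-en-1-one | COc1ccc(C(=O)/C=C/c2ccc(OC)c(OCc3ccccc3)c2)c(O)c1OC
F3 | step 7 | 2-(3-benzyloxy-4-methoxyphenyl)-3-hydroxy-7,8-dimethoxy-4H-chromen-4-one | COc1ccc(-c2oc3c(OC)c(OC)ccc3c(=O)c2O)cc1OCc1ccccc1
F0 | step 8 | none | none
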